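**Retrosynthetic overview**
1. Kanzonol X (11) ⇐ tris-TBS ether 10 by fluoride desilylation, which leaves both prenyl groups untouched.
2. 10 ⇐ achiral isoflavylium ion released from 2-methoxy-2H-chromene 9; a chiral Brønsted acid / Hantzsch ester cascade reduction sets C3, the only stereocentre.
3. 9 ⇐ salicylaldehyde 5 (A ring + C4) and aryl enol ether 8 (B ring + C3, C2) by o-quinone-methide [4+2], forming C3–C4 and O1–C2. The pyran is the only ring made in the route.
4. 8 ⇐ aldehyde 6 (Wittig). 5 and 6 ⇐ one aldehyde 3, because both aryl rings are the same 4-substituted 2-prenylresorcinol. 3 ⇐ 2,4-dihydroxybenzaldehyde + prenyl bromide.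

The catalyst enantiomer is chosen to give (3R)-10. The sense of induction is unknown for this new substrate class and must be checked on the first run (chiral HPLC, CD against known (3R)-isoflavans).

Abbreviations: prenyl = 3-methylbut-2-en-1-yl; TBS = tert-butyldimethylsilyl.

**Step 1**
Reactants: 1, 2,4-dihydroxybenzaldehyde; 2, prenyl bromide
Product: 3, 2,4-dihydroxy-3-prenylbenzaldehyde
Conditions: KOH (10% aq), 0 °C → rt; chromatography to remove 5-prenyl and O-prenyl isomers
Reagents that add atoms: prenyl bromide, CC(C)=CCBr
Why: C-alkylation of the ambident resorcinol phenoxide in water goes mainly at C3, the carbon flanked by both oxygens; the yield is modest (about 25–30% expected) but it is one step from bulk materials.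

**Step 2**
Reactants: 3; 4, TBSCl
Product: 5, 4-(TBS-oxy)-2-hydroxy-3-prenylbenzaldehyde
Conditions: TBSCl (1.05 equiv), imidazole, CH2Cl2, 0 °C
Reagents that add atoms: TBSCl, CC(C)(C)[Si](C)(C)Cl
Why: chemoselective silylation; the 2-OH is hydrogen-bonded to the aldehyde and flanked on both sides, so only the 4-OH reacts.

**Step 3**
Reactants: 3; 4, TBSCl
Product: 6, 2,4-bis(TBS-oxy)-3-prenylbenzaldehyde
Conditions: TBSCl (3 equiv), imidazole, DMAP (cat.), DMF, 40 °C
Reagents that add atoms: TBSCl, CC(C)(C)[Si](C)(C)Cl
Why: exhaustive phenol silylation under forcing conditions; the ortho oxygen must be capped so the later enol ether cannot close to a benzofuran.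

**Step 4**
Reactants: 6; 7, (methoxymethyl)triphenylphosphonium chloride
Product: 8, 1-(2-methoxyvinyl)-2,4-bis(TBS-oxy)-3-prenylbenzene (E/Z mixture, used as such)
Conditions: MeOCH2PPh3Cl, NaHMDS, THF, −78 → 0 °C
Reagents that add atoms: (methoxymethyl)triphenylphosphonium chloride, COC[P+](c1ccccc1)(c1ccccc1)c1ccccc1.[Cl-]
Why: Wittig methoxymethylenation of a non-enolisable aldehyde; the amide base avoids alkoxide attack on the aryl silyl ethers, and the alkene geometry is irrelevant because it is lost later.

**Step 5**
Reactants: 5; 8 (1.1 equiv)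
Product: 9, rac-2-methoxy-3-[2,4-bis(TBS-oxy)-3-prenylphenyl]-7-(TBS-oxy)-8-prenyl-2H-chromene
Conditions: HC(OMe)3 (3 equiv), PPTS (10 mol %), CH2Cl2, rt; then PhMe, 4 Å MS, 80 °C (−MeOH); Et3N-deactivated silica
Reagents that add atoms: none (trimethyl orthoformate only removes water; the 2-OMe comes from 8)
Why: three-component o-quinone-methide inverse-demand hetero-Diels–Alder, in which the acetal of 5 ionises to the o-quinone-methide oxocarbenium, the aryl-bearing carbon of 8 bonds to the benzylic carbon and the phenol oxygen closes onto the MeO-bearing carbon to give the 2,4-dimethoxyisoflavan; acid-mediated loss of the 4-OMe then gives the conjugated chromene acetal, whose racemic C2 is erased in step 6.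

**Step 6**
Reactants: 9
Product: 10, (R)-3-[2,4-bis(TBS-oxy)-3-prenylphenyl]-7-(TBS-oxy)-8-prenylchroman
Conditions: 3,3′-bis(2,4,6-triisopropylphenyl)-BINOL N-triflylphosphoramide (10 mol %, whichever enantiomer delivers (3R)-10), Hantzsch ester (diethyl 2,6-dimethyl-1,4-dihydropyridine-3,5-dicarboxylate, 2.5 equiv), PhMe, 5 Å MS, 40 °C, slow addition of 9
Reagents that add atoms: none (hydrogen only)
Why: Proposed new method: the chiral acid ionises the acetal to the achiral isoflavylium (3-arylbenzopyrylium) ion paired with the chiral phosphoramidate, the soft 1,4-selective Hantzsch ester delivers hydride to C4 to give the 3-aryl-4H-chromene (a cyclic enol ether), the chiral acid protonates C3 on one face inside the ion-pair pocket (this, or the following hydride transfer under Curtin–Hammett control, sets the (R) centre), and a second hydride to the C2 oxocarbenium gives the chroman irreversibly without touching the isolated prenyl alkenes; the closest known reaction types are the chiral phosphoric acid / Hantzsch ester cascade reduction of 3-substituted quinolines (1,4-hydride, enantioselective protonation, 1,2-hydride), the same catalysts reducing benzopyrylium ions to 4H-chromenes, and chiral N-triflyl(thio)phosphoramide protonation of α-aryl cyclic silyl enol ethers, while the all-oxygen cascade on an isoflavylium ion has not been shown.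

**Step 7**
Reactants: 10
Product: 11, Kanzonol X, (R)-3-(2,4-dihydroxy-3-prenylphenyl)-8-prenylchroman-7-ol
Conditions: TBAF (3.5 equiv), AcOH (3.5 equiv), THF, 0 °C, degassed
Reagents that add atoms: none
Why: fluoride desilylation of three aryl silyl ethers under buffered, non-acidic conditions, so the o-prenylphenols do not cyclise and the non-acidic C3–H cannot epimerise.

**Compound list**
1 | 2,4-dihydroxybenzaldehyde | O=Cc1ccc(O)cc1O | starting material
2 | prenyl bromide (1-bromo-3-methylbut-2-ene) | CC(C)=CCBr | starting material
3 | 2,4-dihydroxy-3-prenylbenzaldehyde | O=Cc1ccc(O)c(CC=C(C)C)c1O | intermediate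
4 | tert-butyldimethylsilyl chloride | CC(C)(C)[Si](C)(C)Cl | starting material
5 | 4-(TBS-oxy)-2-hydroxy-3-prenylbenzaldehyde | O=Cc1ccc(O[Si](C)(C)C(C)(C)C)c(CC=C(C)C)c1O | intermediate
6 | 2,4-bis(TBS-oxy)-3-prenylbenzaldehyde | O=Cc1ccc(O[Si](C)(C)C(C)(C)C)c(CC=C(C)C)c1O[Si](C)(C)C(C)(C)C | intermediate
7 | (methoxymethyl)triphenylphosphonium chloride | COC[P+](c1ccccc1)(c1ccccc1)c1ccccc1.[Cl-] | starting material
8 | 1-(2-methoxyvinyl)-2,4-bis(TBS-oxy)-3-prenylbenzene (E/Z) | COC=Cc1ccc(O[Si](C)(C)C(C)(C)C)c(CC=C(C)C)c1O[Si](C)(C)C(C)(C)C | intermediate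
9 | rac-2-methoxy-3-[2,4-bis(TBS-oxy)-3-prenylphenyl]-7-(TBS-oxy)-8-prenyl-2H-chromene | COC1Oc2c(CC=C(C)C)c(O[Si](C)(C)C(C)(C)C)ccc2C=C1c1ccc(O[Si](C)(C)C(C)(C)C)c(CC=C(C)C)c1O[Si](C)(C)C(C)(C)C | intermediate
10 | (R)-3-[2,4-bis(TBS-oxy)-3-prenylphenyl]-7-(TBS-oxy)-8-prenylchroman | CC(C)=CCc1c(O[Si](C)(C)C(C)(C)C)ccc([C@@H]2COc3c(ccc(O[Si](C)(C)C(C)(C)C)c3CC=C(C)C)C2)c1O[Si](C)(C)C(C)(C)C | intermediate
11 | Kanzonol X | CC(C)=CCc1c(O)ccc([C@@H]2COc3c(ccc(O)c3CC=C(C)C)C2)c1O | target

**Totals**
Total steps: 7. Longest linear sequence: 6 (steps 1, 3, 4, 5, 6, 7); step 2 is a one-step side branch.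

**Steps most likely to fail, with fallbacks**
- **Step 6 (proposed new cascade reduction).** Hydride may add at C2 instead of C4, giving the isoflav-3-ene, which stalls or is reduced with poor selectivity; the aryl enol ether may protonate slowly; or the ee may be low. Fallback with known chemistry: give up the pyrylium route and prepare the racemic 2-(B-aryl)-3-(A-aryl)propanoic acid by benzylating the B-ring arylacetate enolate with the A-ring benzyl bromide. Deracemise it by the known chiral disulfonimide-catalysed enantioselective protonation of its bis-silyl ketene acetal, a method established for α-aryl alkanoic acids. Then reduce with LiAlH4 and close the pyran by Mitsunobu etherification to reach 10.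
- **Step 5 (o-quinone-methide union and MeOH elimination).** The C3–C4 bond joins two ortho-substituted benzylic carbons, and 8 may instead cyclise to a benzofuran or add to transient pyrylium. Fallback: hydrolyse 8 to the arylacetaldehyde and oxidise it (Pinnick) to the arylacetic acid. Condense this with 5 (Perkin–Oglialoro) to the 3-arylcoumarin, then reduce with DIBAL at −78 °C and treat with MeOH/PPTS to reach the same acetal 9.
- **Step 1 (direct C-prenylation).** Yield is low and separation from the 5-prenyl and O-prenyl isomers may be poor. Fallback: regiospecific directed ortho-metalation. Lithiate 1,3-bis(methoxymethoxy)benzene at C2 and trap with prenyl bromide (Cu), then carry out a second ortho-lithiation and DMF formylation. MOM groups then replace TBS, with the chelated ortho-MOM removed selectively for the A-ring partner.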